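The ten-membered ring is closed last, between C8 (the carbinol carbon that carries the angelate) and C9 (the ring CH2 next to it). The homoallylic array C8(O)–C9H2–C10(CHO)=C1 inside that ring is the retron of an allylboration. The precursor is therefore open-chain: the cis-fused α-methylene lactone bears a C8 aldehyde, and the far end is an α-chiral allyl pinacol boronate (boron on C1, C9 as terminal =CH2, C14 masked as acetal). One closed, six-membered transition state forms C8–C9, relays the C1–B configuration to the 8S carbinol and sets the ring-cis C1=C10 alkene. The lactone half (catalytic asymmetric allylboration) and the boronate half (lithiation–borylation) are joined by Negishi coupling.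

Key step: step 14

Numbering used below (germacrane): ring C1–C10; C6 carries the lactone oxygen; C7–C11(=C13H2)–C12(=O) completes the lactone; C8 carries the angelate; C14 is the CHO on C10; C15 is the CH2OH on C4. The target is 6R,7S,8S, with a cis-fused lactone and both ring alkenes cis within the ring.

Assumption: (S)-TRIP is taken to direct allyl transfer to the Si face of enal 9, the mirror image of the Re-face preference known for (R)-TRIP; compounds 6 and 12 are taken as purchasable (each is otherwise one step from but-2-yne-1,4-diol or acrolein diethyl acetal).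

Step 1
Reactants: 1 methyl acrylate; 2 (tert-butyldimethylsilyloxy)acetaldehyde
Product: 3 methyl 4-[(tert-butyldimethylsilyl)oxy]-3-hydroxy-2-methylidenebutanoate (racemic)
Conditions: DABCO (0.5 equiv), neat, rt
Reagents that add atoms: none
Why: Morita–Baylis–Hillman reaction of a reactive α-alkoxy aldehyde; the racemic carbinol centre does not matter because it is erased in step 3.

Step 2
Reactants: 3 Baylis–Hillman alcohol
Product: 4 methyl 3-acetoxy-4-[(tert-butyldimethylsilyl)oxy]-2-methylidenebutanoate (racemic)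
Conditions: Ac2O, pyridine, DMAP (cat.), CH2Cl2, 0 °C
Reagents that add atoms: acetic anhydride CC(=O)OC(C)=O
Why: standard acetylation turns the secondary allylic alcohol into the leaving group for allylic borylation.

Step 3
Reactants: 4 Baylis–Hillman acetate
Product: 5 methyl (2E)-4-[(tert-butyldimethylsilyl)oxy]-2-[(4,4,5,5-tetramethyl-1,3,2-dioxaborolan-2-yl)methyl]but-2-enoate (CH2OTBS cis to CH2B)
Conditions: B2pin2, Pd2(dba)3 (cat.), toluene, 50 °C
Reagents that add atoms: bis(pinacolato)diboron CC1(C)OB(OC1(C)C)B1OC(C)(C)C(C)(C)O1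
Why: Pd-catalysed allylic borylation of a Baylis–Hillman acetate via the π-allyl complex should put boron on the CH2 terminus and give the conjugated ester with CH2OTBS trans to CO2Me, the geometry equivalent to a (Z)-crotyl reagent.

Step 4
Reactants: 6 4-[(tert-butyldiphenylsilyl)oxy]but-2-yn-1-ol
Product: 8 (2Z)-4-[(tert-butyldiphenylsilyl)oxy]-3-iodobut-2-en-1-ol, via vinylalanate 7 (not isolated)
Conditions: Red-Al, THF, 0 °C; then I2, THF, −78 °C to 0 °C
Reagents that add atoms: iodine II
Why: hydroxyl-directed trans-hydroalumination places aluminium on C3 in a five-membered alanate, and iodinolysis with retention should give the (Z)-3-iodo allylic alcohol, which fixes the later C4=C5 geometry (C3 cis to C6).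

Step 5
Reactants: 8 (Z)-iodo allylic alcohol
Product: 9 (2Z)-4-[(tert-butyldiphenylsilyl)oxy]-3-iodobut-2-enal
Conditions: MnO2, CH2Cl2, rt
Reagents that add atoms: none
Why: neutral allylic oxidation on MnO2 should leave the Z geometry of the β-iodo enal intact.

Step 6
Reactants: 9 (Z)-β-iodo enal; 5 allyl boronate
Product: 11 (4S,5S)-4-{[(tert-butyldimethylsilyl)oxy]methyl}-5-[(1Z)-3-[(tert-butyldiphenylsilyl)oxy]-2-iodoprop-1-en-1-yl]-3-methylideneoxolan-2-one (cis-lactone), via borate ester 10 (not isolated)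
Conditions: (S)-TRIP (10 mol%), 4 Å MS, toluene, rt; then p-TsOH (cat.), CH2Cl2, rt
Reagents that add atoms: none
Why: chiral phosphoric acid-catalysed allylboration through a closed chair, in which the CH2OTBS group cis to CH2B sits axial and gives the syn adduct (hence the cis-lactone after lactonisation of the borate), while (S)-TRIP should direct attack to the Si face of the enal and so set C6 and, with it, C7.

Step 7
Reactants: 12 2-bromo-3,3-diethoxyprop-1-ene
Product: 14 2-(3,3-diethoxyprop-1-en-2-yl)-4,4,5,5-tetramethyl-1,3,2-dioxaborolane, via vinyllithium 13 (not isolated)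
Conditions: t-BuLi (2 equiv), Et2O, −78 °C; then i-PrOBpin, −78 °C to rt
Reagents that add atoms: 2-isopropoxy-4,4,5,5-tetramethyl-1,3,2-dioxaborolane CC(C)OB1OC(C)(C)C(C)(C)O1
Why: bromine–lithium exchange gives the α-lithio acrolein acetal, which is trapped by the isopropoxy boronate.

Step 8
Reactants: 15 3-[(4-methoxybenzyl)oxy]propan-1-ol
Product: 16 3-[(4-methoxybenzyl)oxy]propyl N,N-diisopropylcarbamate
Conditions: i-Pr2NCOCl, Et3N, toluene, reflux
Reagents that add atoms: N,N-diisopropylcarbamoyl chloride CC(C)N(C(C)C)C(=O)Cl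
Why: carbamoylation installs the directing and leaving group needed for lithiation–borylation.

Step 9
Reactants: 16 carbamate; 14 alkenyl boronate
Product: 19 2-[(3S)-1,1-diethoxy-5-[(4-methoxybenzyl)oxy]-2-methylidenepentan-3-yl]-4,4,5,5-tetramethyl-1,3,2-dioxaborolane, via lithiated carbamate 17 (not isolated), via boronate complex 18 (not isolated)
Conditions: s-BuLi, (+)-sparteine, Et2O, −78 °C; then 14, −78 °C; then MgBr2·OEt2, reflux
Reagents that add atoms: none
Why: lithiation–borylation: (+)-sparteine-mediated deprotonation should give the (R)-lithio carbamate, borylation proceeds with retention and the alkenyl group then migrates from boron to carbon with inversion, which should give the (S)-α-substituted allyl boronate (the C1 stereocentre).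

Step 10
Reactants: 19 PMB ether
Product: 20 (3S)-5,5-diethoxy-4-methylidene-3-(4,4,5,5-tetramethyl-1,3,2-dioxaborolan-2-yl)pentan-1-ol
Conditions: DDQ, CH2Cl2/pH 7 buffer, 0 °C
Reagents that add atoms: none
Why: oxidative cleavage of the PMB ether under buffered neutral conditions should spare the acetal and the allyl boronate.

Step 11
Reactants: 20 primary alcohol
Product: 21 2-[(3S)-1,1-diethoxy-5-iodo-2-methylidenepentan-3-yl]-4,4,5,5-tetramethyl-1,3,2-dioxaborolane
Conditions: I2, PPh3, imidazole, CH2Cl2, 0 °C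
Reagents that add atoms: iodine II
Why: Appel-type iodination of the primary alcohol under imidazole-buffered conditions.

Step 12
Reactants: 21 alkyl iodide; 11 vinyl iodide lactone
Product: 23 (4S,5R)-4-{[(tert-butyldimethylsilyl)oxy]methyl}-5-[(1E,5S)-2-{[(tert-butyldiphenylsilyl)oxy]methyl}-7,7-diethoxy-6-methylidene-5-(4,4,5,5-tetramethyl-1,3,2-dioxaborolan-2-yl)hept-1-en-1-yl]-3-methylideneoxolan-2-one, via alkylzinc iodide 22 (not isolated)
Conditions: Zn dust, LiCl, THF, 30 °C; then 11, Pd2(dba)3 (cat.), SPhos, THF, rt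
Reagents that add atoms: none
Why: Negishi sp3–sp2 coupling; the alkylzinc transmetalates far faster than the base-free allyl boronate, and the vinyl iodide couples with retention so that C3 ends up cis to C6.

Step 13
Reactants: 23 bis-silyl ether
Product: 24 (4S,5R)-4-(hydroxymethyl)-5-[(1E,5S)-2-{[(tert-butyldiphenylsilyl)oxy]methyl}-7,7-diethoxy-6-methylidene-5-(4,4,5,5-tetramethyl-1,3,2-dioxaborolan-2-yl)hept-1-en-1-yl]-3-methylideneoxolan-2-one
Conditions: CSA (cat.), EtOH/CH2Cl2, 0 °C
Reagents that add atoms: none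
Why: acid-catalysed solvolysis removes the primary TBS ether while the TBDPS ether and, in ethanol, the diethyl acetal persist.

Step 14
Reactants: 24 primary alcohol
Product: 27 (6R,7S,8S)-15-[(tert-butyldiphenylsilyl)oxy]-14,14-diethoxy-8-hydroxygermacra-1(10),4,11(13)-trien-12,6-olide (both ring alkenes ring-cis), via aldehyde 25 (not isolated), via borate 26 (not isolated)
Conditions: Dess–Martin periodinane, NaHCO3, CH2Cl2, 0 °C; filter; toluene (about 1 mM), 50 °C; aq. NaHCO3 work-up
Reagents that add atoms: none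
Why: Dess–Martin oxidation unveils the C8 aldehyde, which is captured intramolecularly by the allyl boronate: boron binds the carbonyl oxygen and C9 (the γ-carbon) attacks C8 through a chair-like six-membered transition state (B, O, C8, C9, C10, C1) while C1=C10 forms and boron moves to O8. The closest known reactions are the intermolecular allylborations of aldehydes with α-substituted, 2-substituted allyl pinacol boronates and the ring-closing allylborations of ω-formyl allyl boronates that give five- to seven-membered rings. The ten-membered carbocycle is closed in an endo mode: all three allyl carbons end up inside the ring, and the O–B link bridges C8 and C1 in the transition state. The one new stereocentre, C8, is controlled by the boron-bearing C1: with C2 axial and C7 equatorial the (1S)-boronate delivers C9 to the face that gives 8S, the same face that Felkin–Anh control by C7 favours (C11 anti to the incoming carbon). The step needs ring closure to beat oligomerisation (high dilution; two cis alkenes and the lactone pre-organise the chain), γ-attack (inherent, since pinacol allyl boronates do not undergo 1,3-boron shifts at this temperature) and the ring-cis alkene (A1,2 strain between the C14 acetal on C10 and an equatorial C2 enforces axial C2).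

Step 15
Reactants: 27 macrocyclic alcohol; 28 angelic acid
Product: 30 (6R,7S,8S)-8-angeloyloxy-15-[(tert-butyldiphenylsilyl)oxy]-14,14-diethoxygermacra-1(10),4,11(13)-trien-12,6-olide, via mixed anhydride 29 (not isolated)
Conditions: 28, 2,4,6-trichlorobenzoyl chloride, Et3N, toluene, rt; then 27, toluene, 60 °C (no DMAP)
Reagents that add atoms: none
Why: Yamaguchi-type mixed-anhydride esterification without nucleophilic catalyst acylates the hindered C8 alcohol and should avoid angelate-to-tiglate isomerisation.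

Step 16
Reactants: 30 protected target
Product: 31 CNP0173211.3, (6R,7S,8S)-8-angeloyloxy-15-hydroxy-14-oxogermacra-1(10),4,11(13)-trien-12,6-olide
Conditions: HF·pyridine, THF, 0 °C to rt; then H2O
Reagents that add atoms: water O
Why: fluoride removes the TBDPS ether and the aqueous acidic medium hydrolyses the very labile enal acetal, conditions that the angelate and the α-methylene lactone should survive.

Compound list
1 | methyl acrylate | C=CC(=O)OC | starting material
2 | (tert-butyldimethylsilyloxy)acetaldehyde | O=CCO[Si](C)(C)C(C)(C)C | starting material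
3 | methyl 4-[(tert-butyldimethylsilyl)oxy]-3-hydroxy-2-methylidenebutanoate (racemic) | C=C(C(=O)OC)C(O)CO[Si](C)(C)C(C)(C)C | intermediate
4 | methyl 3-acetoxy-4-[(tert-butyldimethylsilyl)oxy]-2-methylidenebutanoate (racemic) | C=C(C(=O)OC)C(OC(C)=O)CO[Si](C)(C)C(C)(C)C | intermediate
5 | methyl (2E)-4-[(tert-butyldimethylsilyl)oxy]-2-[(pinacolboryl)methyl]but-2-enoate | COC(=O)/C(CB1OC(C)(C)C(C)(C)O1)=C/CO[Si](C)(C)C(C)(C)C | intermediate
6 | 4-[(tert-butyldiphenylsilyl)oxy]but-2-yn-1-ol | OCC#CCO[Si](c1ccccc1)(c1ccccc1)C(C)(C)C | starting material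
7 | cyclic sodium vinylalanate (Al on C3, chelated by the C1 alkoxide, two 2-methoxyethoxy ligands) | [Na+].COCCO[Al-]1(OCCOC)OCC=C1CO[Si](c1ccccc1)(c1ccccc1)C(C)(C)C | intermediate (not isolated)
8 | (2Z)-4-[(tert-butyldiphenylsilyl)oxy]-3-iodobut-2-en-1-ol | OC/C=C(/CO[Si](c1ccccc1)(c1ccccc1)C(C)(C)C)I | intermediate
9 | (2Z)-4-[(tert-butyldiphenylsilyl)oxy]-3-iodobut-2-enal | O=C/C=C(/CO[Si](c1ccccc1)(c1ccccc1)C(C)(C)C)I | intermediate
10 | methyl (3S,4S,5Z)-3-{[(tert-butyldimethylsilyl)oxy]methyl}-7-[(tert-butyldiphenylsilyl)oxy]-6-iodo-2-methylidene-4-[(pinacolboryl)oxy]hept-5-enoate (3,4-syn) | COC(=O)C(=C)[C@@H](CO[Si](C)(C)C(C)(C)C)[C@H](OB1OC(C)(C)C(C)(C)O1)/C=C(/CO[Si](c1ccccc1)(c1ccccc1)C(C)(C)C)I | intermediate (not isolated)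
11 | (4S,5S)-4-{[(tert-butyldimethylsilyl)oxy]methyl}-5-[(1Z)-3-[(tert-butyldiphenylsilyl)oxy]-2-iodoprop-1-en-1-yl]-3-methylideneoxolan-2-one (cis) | C=C1C(=O)O[C@@H]([C@@H]1CO[Si](C)(C)C(C)(C)C)/C=C(/CO[Si](c1ccccc1)(c1ccccc1)C(C)(C)C)I | intermediate
12 | 2-bromo-3,3-diethoxyprop-1-ene | C=C(Br)C(OCC)OCC | starting material
13 | (3,3-diethoxyprop-1-en-2-yl)lithium | [Li]C(=C)C(OCC)OCC | intermediate (not isolated)
14 | 2-(3,3-diethoxyprop-1-en-2-yl)-4,4,5,5-tetramethyl-1,3,2-dioxaborolane | C=C(C(OCC)OCC)B1OC(C)(C)C(C)(C)O1 | intermediate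
15 | 3-[(4-methoxybenzyl)oxy]propan-1-ol | OCCCOCc1ccc(OC)cc1 | starting material
16 | 3-[(4-methoxybenzyl)oxy]propyl N,N-diisopropylcarbamate | CC(C)N(C(C)C)C(=O)OCCCOCc1ccc(OC)cc1 | intermediate
17 | (1R)-1-lithio-3-[(4-methoxybenzyl)oxy]propyl N,N-diisopropylcarbamate (sparteine complex) | COc1ccc(COCC[C@@H]([Li])OC(=O)N(C(C)C)C(C)C)cc1 | intermediate (not isolated)
18 | lithium boronate complex of 17 with 14 (boron on the former C–Li carbon, retention) | [Li+].COc1ccc(COCC[C@@H]([B-]2(C(=C)C(OCC)OCC)OC(C)(C)C(C)(C)O2)OC(=O)N(C(C)C)C(C)C)cc1 | intermediate (not isolated)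
19 | 2-[(3S)-1,1-diethoxy-5-[(4-methoxybenzyl)oxy]-2-methylidenepentan-3-yl]-4,4,5,5-tetramethyl-1,3,2-dioxaborolane | COc1ccc(COCC[C@H](B2OC(C)(C)C(C)(C)O2)C(=C)C(OCC)OCC)cc1 | intermediate
20 | (3S)-5,5-diethoxy-4-methylidene-3-(4,4,5,5-tetramethyl-1,3,2-dioxaborolan-2-yl)pentan-1-ol | OCC[C@H](B1OC(C)(C)C(C)(C)O1)C(=C)C(OCC)OCC | intermediate
21 | 2-[(3S)-1,1-diethoxy-5-iodo-2-methylidenepentan-3-yl]-4,4,5,5-tetramethyl-1,3,2-dioxaborolane | ICC[C@H](B1OC(C)(C)C(C)(C)O1)C(=C)C(OCC)OCC | intermediate
22 | [(3S)-5,5-diethoxy-4-methylidene-3-(pinacolboryl)pentyl]zinc iodide | I[Zn]CC[C@H](B1OC(C)(C)C(C)(C)O1)C(=C)C(OCC)OCC | intermediate (not isolated)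
23 | (4S,5R)-4-{[(tert-butyldimethylsilyl)oxy]methyl}-5-[(1E,5S)-2-{[(tert-butyldiphenylsilyl)oxy]methyl}-7,7-diethoxy-6-methylidene-5-(pinacolboryl)hept-1-en-1-yl]-3-methylideneoxolan-2-one | C=C1C(=O)O[C@@H]([C@@H]1CO[Si](C)(C)C(C)(C)C)/C=C(/CO[Si](c1ccccc1)(c1ccccc1)C(C)(C)C)CC[C@H](B1OC(C)(C)C(C)(C)O1)C(=C)C(OCC)OCC | intermediate
24 | (4S,5R)-4-(hydroxymethyl) analogue of 23 (C8 alcohol) | C=C1C(=O)O[C@@H]([C@@H]1CO)/C=C(/CO[Si](c1ccccc1)(c1ccccc1)C(C)(C)C)CC[C@H](B1OC(C)(C)C(C)(C)O1)C(=C)C(OCC)OCC | intermediate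
25 | (2R,3R)-2-[(1E,5S)-2-{[(tert-butyldiphenylsilyl)oxy]methyl}-7,7-diethoxy-6-methylidene-5-(pinacolboryl)hept-1-en-1-yl]-4-methylidene-5-oxooxolane-3-carbaldehyde (C8 aldehyde) | C=C1C(=O)O[C@@H]([C@@H]1C=O)/C=C(/CO[Si](c1ccccc1)(c1ccccc1)C(C)(C)C)CC[C@H](B1OC(C)(C)C(C)(C)O1)C(=C)C(OCC)OCC | intermediate (not isolated)
26 | 8-O-pinacolboryl derivative of 27 | C=C1C(=O)O[C@@H]2/C=C(/CO[Si](c3ccccc3)(c3ccccc3)C(C)(C)C)CC/C=C(/C(OCC)OCC)C[C@H](OB3OC(C)(C)C(C)(C)O3)[C@H]12 | intermediate (not isolated)
27 | (6R,7S,8S)-15-[(tert-butyldiphenylsilyl)oxy]-14,14-diethoxy-8-hydroxygermacra-1(10),4,11(13)-trien-12,6-olide (ring-cis alkenes, cis-lactone) | C=C1C(=O)O[C@@H]2/C=C(/CO[Si](c3ccccc3)(c3ccccc3)C(C)(C)C)CC/C=C(/C(OCC)OCC)C[C@H](O)[C@H]12 | intermediate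
28 | angelic acid, (2Z)-2-methylbut-2-enoic acid | C/C=C(/C)C(=O)O | starting material
29 | angelic 2,4,6-trichlorobenzoic anhydride | C/C=C(/C)C(=O)OC(=O)c1c(Cl)cc(Cl)cc1Cl | intermediate (not isolated)
30 | (6R,7S,8S)-8-angeloyloxy-15-[(tert-butyldiphenylsilyl)oxy]-14,14-diethoxygermacra-1(10),4,11(13)-trien-12,6-olide | C=C1C(=O)O[C@@H]2/C=C(/CO[Si](c3ccccc3)(c3ccccc3)C(C)(C)C)CC/C=C(/C(OCC)OCC)C[C@H](OC(=O)/C(C)=C\C)[C@H]12 | intermediate
31 | CNP0173211.3, (6R,7S,8S)-8-angeloyloxy-15-hydroxy-14-oxogermacra-1(10),4,11(13)-trien-12,6-olide | C=C1C(=O)O[C@@H]2/C=C(/CO)CC/C=C(/C=O)C[C@H](OC(=O)/C(C)=C\C)[C@H]12 | target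

Total step count: 16. Longest linear sequence: 9 steps (steps 8, 9, 10, 11, 12, 13, 14, 15, 16).

Steps most likely to fail

Step 14. The ring may not tolerate the chair with C7 equatorial, so that C9 is delivered to the other aldehyde face (poor facial selectivity at C8), and intermolecular allylboration may compete if dilution is insufficient. Fallback, setting out from 25 and coming back at 30: the stereochemistry is corrected by inversion instead of by chirality transfer. If cyclisation of 25 runs through the other face, it gives the C8-epimeric borate F1 and, after the same work-up, the (8R)-alcohol F2. F2 is esterified with angelic acid 28 under Mitsunobu conditions (PPh3, DIAD, toluene, 0 °C), which inverts C8 and gives 30 directly.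

Step 6. The ester-deactivated, (Z)-crotyl-type boronate may react so slowly under acid catalysis that an uncatalysed background reaction, or addition–elimination at the β-iodo enal, erodes enantiocontrol. Fallback, setting out from 9 (and 3) and coming back at 24: a racemic, reliably syn-selective Barbier reaction followed by enzymatic resolution. Alcohol 3 is converted with NBS/Me2S into methyl (2Z)-2-(bromomethyl)-4-[(tert-butyldimethylsilyl)oxy]but-2-enoate F3. Indium-mediated coupling of F3 with 9 in THF/H2O gives the racemic syn hydroxy ester F4 (not isolated), which lactonises with p-TsOH to the racemic cis-lactone F5. CSA in EtOH removes the TBS group to give the racemic alcohol F6. Lipase-catalysed acetylation (lipase PS, vinyl acetate) separates the unreacted (4S,5S)-alcohol F7 from the acetate of its antipode F8; should the enzyme prefer the other enantiomer, the acetate is the one kept and cleaved enzymatically. Negishi coupling of F7 with excess 22, as in step 12, gives 24.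

Step 9. Ate-complex formation between the lithiated carbamate and the α-branched alkenyl boronate may be slow or reversible, benzylic lithiation of the PMB ether may compete, and the enantiomeric ratio may erode. Fallback, setting out from 16 and coming back at 19: the order of C–B and C–C bond formation is reversed. Lithiated carbamate 17 is trapped with i-PrOBpin to give the isolable (1R)-3-[(4-methoxybenzyl)oxy]-1-(pinacolboryl)propyl N,N-diisopropylcarbamate F9 with retention. Vinyllithium 13 (from 12) is then added at −78 °C, which forms complex 18 irreversibly, and warming gives 19.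

Further compounds
F1 | step 14 | 8-O-pinacolboryl derivative of the (8R)-epimer of 27 (not isolated) | C=C1C(=O)O[C@@H]2/C=C(/CO[Si](c3ccccc3)(c3ccccc3)C(C)(C)C)CC/C=C(/C(OCC)OCC)C[C@@H](OB3OC(C)(C)C(C)(C)O3)[C@H]12
F2 | step 14 | (6R,7S,8R)-15-[(tert-butyldiphenylsilyl)oxy]-14,14-diethoxy-8-hydroxygermacra-1(10),4,11(13)-trien-12,6-olide (C8 epimer of 27) | C=C1C(=O)O[C@@H]2/C=C(/CO[Si](c3ccccc3)(c3ccccc3)C(C)(C)C)CC/C=C(/C(OCC)OCC)C[C@@H](O)[C@H]12
F3 | step 6 | methyl (2Z)-2-(bromomethyl)-4-[(tert-butyldimethylsilyl)oxy]but-2-enoate | COC(=O)/C(CBr)=C/CO[Si](C)(C)C(C)(C)C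
F4 | step 6 | methyl (3RS,4RS,5Z)-3-{[(tert-butyldimethylsilyl)oxy]methyl}-7-[(tert-butyldiphenylsilyl)oxy]-4-hydroxy-6-iodo-2-methylidenehept-5-enoate (racemic syn adduct, not isolated) | COC(=O)C(=C)[C@@H](CO[Si](C)(C)C(C)(C)C)[C@H](O)/C=C(/CO[Si](c1ccccc1)(c1ccccc1)C(C)(C)C)I.COC(=O)C(=C)[C@H](CO[Si](C)(C)C(C)(C)C)[C@@H](O)/C=C(/CO[Si](c1ccccc1)(c1ccccc1)C(C)(C)C)I
F5 | step 6 | racemic cis-lactone (racemate of 11) | C=C1C(=O)O[C@@H]([C@@H]1CO[Si](C)(C)C(C)(C)C)/C=C(/CO[Si](c1ccccc1)(c1ccccc1)C(C)(C)C)I.C=C1C(=O)O[C@H]([C@H]1CO[Si](C)(C)C(C)(C)C)/C=C(/CO[Si](c1ccccc1)(c1ccccc1)C(C)(C)C)I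
F6 | step 6 | racemic cis-4-(hydroxymethyl)-5-[(1Z)-3-[(tert-butyldiphenylsilyl)oxy]-2-iodoprop-1-en-1-yl]-3-methylideneoxolan-2-one | C=C1C(=O)O[C@@H]([C@@H]1CO)/C=C(/CO[Si](c1ccccc1)(c1ccccc1)C(C)(C)C)I.C=C1C(=O)O[C@H]([C@H]1CO)/C=C(/CO[Si](c1ccccc1)(c1ccccc1)C(C)(C)C)I
F7 | step 6 | (4S,5S)-4-(hydroxymethyl)-5-[(1Z)-3-[(tert-butyldiphenylsilyl)oxy]-2-iodoprop-1-en-1-yl]-3-methylideneoxolan-2-one | C=C1C(=O)O[C@@H]([C@@H]1CO)/C=C(/CO[Si](c1ccccc1)(c1ccccc1)C(C)(C)C)I
F8 | step 6 | [(3R,4R)-... antipode] (4R,5R)-4-(acetoxymethyl)-5-[(1Z)-3-[(tert-butyldiphenylsilyl)oxy]-2-iodoprop-1-en-1-yl]-3-methylideneoxolan-2-one | C=C1C(=O)O[C@H]([C@H]1COC(C)=O)/C=C(/CO[Si](c1ccccc1)(c1ccccc1)C(C)(C)C)I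
F9 | step 9 | (1R)-3-[(4-methoxybenzyl)oxy]-1-(4,4,5,5-tetramethyl-1,3,2-dioxaborolan-2-yl)propyl N,N-diisopropylcarbamate | COc1ccc(COCC[C@@H](B2OC(C)(C)C(C)(C)O2)OC(=O)N(C(C)C)C(C)C)cc1
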